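## Retrosynthetic overview
1. Sixteen benzyl ethers are removed by hydrogenolysis at the end. The key cut is 2 + 2 at the central C4(unit 2)–C8(unit 3) bond: a C4 benzylic radical, made by homolytic opening of a 3α,4α-epoxide with trivalent titanium, is joined to a nickel-bound C8 aryl group made from an aryl iodide.
2. The same radical epoxide arylation builds both halves. The lower half comes from the monomeric 3α,4α-epoxide and 8-iodo-epicatechin ether; the upper half comes from the 3β,4β-epoxide and a 6-bromoflav-3-ene. The halogen position, not arene nucleophilicity, decides 4→8 or 4→6.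
3. No flavan-3-ol is ever the coupling electrophile, because every unit comes from one type of (2S)-flav-3-ene. The epoxide face fixes C3 (dioxirane anti to the 2-aryl group gives catechin, bromohydrin/closure syn gives epicatechin). Trans radical capture fixes C4 and leaves each 3-OH free.
4. Ring order per unit: ring A first (resorcinol → phloroglucinol), then pyran ring C (coumarin from ethyl propiolate → chromene acetal). Ring B (catechol-derived boronate) is attached last, enantioselectively at C2. The 6-bromo series branches at the dihydroxycoumarin.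
5. Conventions: units run 1 (top, catechin) to 4 (bottom); α is the face carrying the 2-aryl group and β is the opposite face.

Assumption: the D-tartaric acid derived catalyst is taken to give the 2S chromene drawn; if the sense proves opposite, its L-tartaric mirror image is used and nothing else changes.

## Route

Step 1
Reactants: 1 resorcinol
Product: 4 phloroglucinol, via resorcinol bis(O-Bpin) ether 2 (not isolated), via C5-borylated bis(O-Bpin) ether 3 (not isolated)
Conditions: HBpin (2.1 equiv), THF, rt; [Ir(OMe)(cod)]2 (1.5 mol %), dtbpy (3 mol %), B2pin2 (1.0 equiv), 80 °C; then 30 % aq H2O2, 0 °C to rt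
Reagents that add atoms: hydrogen peroxide, OO (the new oxygen); pinacolborane, CC1(C)OBOC1(C)C, and bis(pinacolato)diboron, CC1(C)OB(OC1(C)C)B1OC(C)(C)C(C)(C)O1 (boron only in 2 and 3)
Why: Iridium-catalysed C–H borylation is sterically governed, so with both hydroxyls masked in situ as O–Bpin ethers only the C5–H flanked by two hydrogens reacts, and peroxide oxidation of the C–B bond plus hydrolysis of the O–B bonds (one-pot C–H borylation/oxidation to phenols) gives the symmetrical triol.

Step 2
Reactants: 4 phloroglucinol; 5 ethyl propiolate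
Product: 6 5,7-dihydroxycoumarin
Conditions: Pd(OAc)2 (2 mol %), CF3CO2H–CH2Cl2, rt
Reagents that add atoms: none
Why: Fujiwara-type hydroarylation of the propiolate by the very electron-rich arene gives the Z-cinnamate, which lactonises at once (a Pechmann-like annulation), and the threefold symmetry of 4 removes any regiochemical question.

Step 3
Reactants: 6 5,7-dihydroxycoumarin
Product: 7 5,7-bis(benzyloxy)coumarin
Conditions: BnBr (2.2 equiv), K2CO3, DMF, 60 °C
Reagents that add atoms: benzyl bromide, BrCc1ccccc1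
Why: Williamson ether synthesis on two acidic phenols, with the lactone inert to carbonate in DMF.

Step 4
Reactants: 7 5,7-bis(benzyloxy)coumarin
Product: 9 5,7-bis(benzyloxy)-2-ethoxy-2H-chromene (racemic), via lactol 8 (not isolated)
Conditions: i-Bu2AlH (1.1 equiv), CH2Cl2, −78 °C, aqueous work-up; crude 8, EtOH, PPTS (5 mol %), 4 Å MS, rt
Reagents that add atoms: ethanol, CCO
Why: Partial lactone reduction stops at the lactol at low temperature and acid-catalysed acetalisation runs through the donor-stabilised chromenylium ion, the racemic acetal centre being erased in step 8.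

Step 5
Reactants: 10 catechol
Product: 11 1,2-bis(benzyloxy)benzene
Conditions: BnBr (2.2 equiv), K2CO3, DMF, 60 °C
Reagents that add atoms: benzyl bromide, BrCc1ccccc1
Why: Williamson ether synthesis.

Step 6
Reactants: 11 1,2-bis(benzyloxy)benzene
Product: 12 4-bromo-1,2-bis(benzyloxy)benzene
Conditions: NBS (1.0 equiv), MeCN, 0 °C to rt
Reagents that add atoms: N-bromosuccinimide, O=C1CCC(=O)N1Br
Why: Electrophilic aromatic bromination goes para to one benzyloxy group, the only unhindered activated position.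

Step 7
Reactants: 12 4-bromo-1,2-bis(benzyloxy)benzene
Product: 15 diethyl [3,4-bis(benzyloxy)phenyl]boronate, via aryllithium 13 (not isolated), via lithium aryltriethoxyborate 14 (not isolated)
Conditions: n-BuLi (1.05 equiv), THF, −78 °C; B(OEt)3 (1.2 equiv), −78 °C to rt; HCl (1.0 equiv, 2 M in Et2O); filter, concentrate
Reagents that add atoms: triethyl borate, CCOB(OCC)OCC; n-butyllithium, [Li]CCCC (lithium only in 13 and 14)
Why: Bromine–lithium exchange, capture by the borate ester and anhydrous protonolysis of the ate complex give the exchangeable diethyl boronate that step 8 needs.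

Step 8
Reactants: 9 5,7-bis(benzyloxy)-2-ethoxy-2H-chromene; 15 diethyl [3,4-bis(benzyloxy)phenyl]boronate
Product: 16 (2S)-5,7-bis(benzyloxy)-2-[3,4-bis(benzyloxy)phenyl]-2H-chromene
Conditions: 15 (1.5 equiv), (2S,3S)-4-(dibenzylamino)-2,3-dihydroxy-4-oxobutanoic acid (10 mol %), Yb(OTf)3 (9 mol %), EtOAc, −20 °C; one recrystallisation
Reagents that add atoms: none
Why: In this enantioselective boronate addition to a chromene acetal (chiral Brønsted acid/Lewis acid catalysis) Yb(OTf)3 ionises the acetal and the tartrate-bound aryl boronate delivers ring B to C2 of the chromenylium ion inside a chiral ion pair, which sets C2 (descriptor S here, same spatial arrangement as 2R in flavan-3-ols), while the peri 5-benzyloxy group shields C4.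

Step 9
Reactants: 6 5,7-dihydroxycoumarin
Product: 18 6-bromo-5,7-dihydroxycoumarin, via 6,8-dibromo-5,7-dihydroxycoumarin 17 (not isolated)
Conditions: NBS (2.0 equiv), MeCN, 0 °C; then Na2SO3 (1.1 equiv), NaHCO3, MeOH–H2O, rt
Reagents that add atoms: N-bromosuccinimide, O=C1CCC(=O)N1Br
Why: Proposed new method: both activated positions C6 and C8 are brominated and sulfite then removes only the bromine para to a free hydroxyl (C8–Br, para to 5-OH, reachable through the para-dienone tautomer), whereas C6–Br has only ortho hydroxyls and the acylated ring oxygen para to it and survives, the closest known reaction type being the tribromination/sulfite debromination of resorcinol that leaves 2-bromoresorcinol.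

Step 10
Reactants: 18 6-bromo-5,7-dihydroxycoumarin
Product: 19 6-bromo-5,7-bis(benzyloxy)coumarin
Conditions: BnBr (2.4 equiv), K2CO3, DMF, 60 °C
Reagents that add atoms: benzyl bromide, BrCc1ccccc1
Why: Williamson ether synthesis, the ortho bromine making both phenols more acidic.

Step 11
Reactants: 19 6-bromo-5,7-bis(benzyloxy)coumarin
Product: 21 6-bromo-5,7-bis(benzyloxy)-2-ethoxy-2H-chromene (racemic), via bromo lactol 20 (not isolated)
Conditions: i-Bu2AlH (1.1 equiv), CH2Cl2, −78 °C, aqueous work-up; crude 20, EtOH, PPTS (5 mol %), 4 Å MS, rt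
Reagents that add atoms: ethanol, CCO
Why: Same partial lactone reduction and acetalisation as in step 4, the aryl bromide being inert to i-Bu2AlH at −78 °C.

Step 12
Reactants: 21 6-bromo-5,7-bis(benzyloxy)-2-ethoxy-2H-chromene; 15 diethyl [3,4-bis(benzyloxy)phenyl]boronate
Product: 22 (2S)-6-bromo-5,7-bis(benzyloxy)-2-[3,4-bis(benzyloxy)phenyl]-2H-chromene
Conditions: 15 (1.5 equiv), (2S,3S)-4-(dibenzylamino)-2,3-dihydroxy-4-oxobutanoic acid (10 mol %), Yb(OTf)3 (9 mol %), EtOAc, −20 °C; one recrystallisation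
Reagents that add atoms: none
Why: Same enantioselective boronate addition to a chromene acetal as in step 8, C2 again being set by the chiral tartrate boronate/chromenylium ion pair and the remote C6 bromine playing no part.

Step 13
Reactants: 16 (2S)-5,7-bis(benzyloxy)-2-[3,4-bis(benzyloxy)phenyl]-2H-chromene
Product: 24 (2R,3R,4R)-5,7-bis(benzyloxy)-2-[3,4-bis(benzyloxy)phenyl]-3,4-epoxychromane (3α,4α-epoxide), via 3β-bromo-4α-hydroxy bromohydrin 23 (not isolated)
Conditions: NBS (1.0 equiv), THF–H2O 4:1, −20 °C, dark; cold extractive work-up; KOt-Bu (1.05 equiv), THF, −40 to 0 °C; filter through basic alumina, use at once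
Reagents that add atoms: water, O (the oxirane oxygen); N-bromosuccinimide, O=C1CCC(=O)N1Br (bromine only in 23)
Why: In this bromohydrin formation/Williamson-type closure the trialkoxystyrene-like C3=C4 bond outcompetes the arenes for Br+, which adds to C3 on the β face anti to the 2-aryl group, water takes the stabilised C4 cation anti to bromine, and the 4α-alkoxide displaces the 3β-bromide from the rear so that the oxirane oxygen ends on the α face (the epicatechin C3 configuration), E2 loss of HBr being impossible because no hydrogen is antiperiplanar to bromine.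

Step 14
Reactants: 24 3α,4α-epoxide
Product: 25 5,7,3',4'-tetra-O-benzyl-(−)-epicatechin (2R,3R)
Conditions: Cp2TiCl2 (10 mol %), Mn powder (1.5 equiv), 2,4,6-collidine·HCl (1.5 equiv), 1,4-cyclohexadiene (4 equiv), THF, rt
Reagents that add atoms: none
Why: In this titanocene-catalysed reductive epoxide opening (Nugent–RajanBabu type) trivalent titanium cleaves the benzylic C4–O bond, the C4 radical takes a hydrogen atom from 1,4-cyclohexadiene and the C3–O bond is never touched, so the 2,3-cis configuration is kept.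

Step 15
Reactants: 25 5,7,3',4'-tetra-O-benzyl-(−)-epicatechin
Product: 26 8-iodo-5,7,3',4'-tetra-O-benzyl-(−)-epicatechin
Conditions: NIS (1.0 equiv), CH2Cl2, −20 °C
Reagents that add atoms: N-iodosuccinimide, O=C1CCC(=O)N1I
Why: In this electrophilic aromatic iodination C8 is flanked by one benzyloxy group and the ring oxygen whereas C6 lies between two benzyloxy groups, so one equivalent of NIS goes to C8, matching the known behaviour of NBS with this ether.

Step 16
Reactants: 26 8-iodo-5,7,3',4'-tetra-O-benzyl-(−)-epicatechin; 24 3α,4α-epoxide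
Product: 27 octa-O-benzyl epicatechin-(4β→8)-epicatechin (octa-O-benzyl procyanidin B2)
Conditions: 24 (1.5 equiv), NiCl2(dme) (10 mol %), 2,2'-bipyridine (10 mol %), Cp2TiCl2 (15 mol %), Mn powder (2.5 equiv), Et3N·HCl (1.2 equiv), DMPU, 25 °C
Reagents that add atoms: none
Why: Proposed new method: trivalent titanium (Cp2TiCl from Cp2TiCl2 and Mn) opens the epoxide homolytically at the benzylic C4–O bond, the planar C4 radical is captured by the aryl nickel species formed from 26 on the β face, anti to the bulky 3α-titanoxy group and the 2α-aryl group, and reductive elimination from trivalent nickel forges the 4β→8 bond while the retained oxygen becomes the free 3α-hydroxyl, the closest known reaction type being the nickel/titanocene cross-electrophile coupling of epoxides with aryl halides that gives trans-2-arylcycloalkanols, here extended to an acid-labile flavene oxide and a doubly ortho-oxygenated aryl iodide.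

Step 17
Reactants: 27 octa-O-benzyl epicatechin-(4β→8)-epicatechin
Product: 28 8-iodo (upper unit) octa-O-benzyl epicatechin-(4β→8)-epicatechin
Conditions: NIS (1.0 equiv), CH2Cl2, −40 to 0 °C
Reagents that add atoms: N-iodosuccinimide, O=C1CCC(=O)N1I
Why: In this electrophilic aromatic iodination the only free C8 position (upper unit) has a single benzyloxy neighbour while both free C6 positions are buried between two benzyloxy groups, so the monomer selectivity of step 15 carries over.

Step 18
Reactants: 16 (2S)-5,7-bis(benzyloxy)-2-[3,4-bis(benzyloxy)phenyl]-2H-chromene; 22 (2S)-6-bromo-5,7-bis(benzyloxy)-2-[3,4-bis(benzyloxy)phenyl]-2H-chromene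
Product: 30 tetra-O-benzylcatechin-(4α→6)-[(2S)-tetra-O-benzylflav-3-ene], via 3β,4β-epoxide 29 (not isolated)
Conditions: (a) 16 (1.5 equiv), dimethyldioxirane, acetone–CH2Cl2, −40 °C, volatiles off below −20 °C; (b) crude 29 added over 2 h to 22, NiCl2(dme) (15 mol %), 2,2'-bipyridine (15 mol %), Cp2TiCl2 (20 mol %), Mn powder (3 equiv), Et3N·HCl (1.5 equiv), DMPU, 25–40 °C
Reagents that add atoms: dimethyldioxirane, CC1(C)OO1
Why: Proposed new method: neutral dioxirane epoxidation occurs anti to the 2α-aryl group and so places the oxygen at 3β (catechin C3), homolytic C4–O opening by trivalent titanium gives the C4 radical, which the aryl nickel species from the C6–Br bond of 22 captures on the α face anti to the 3β-titanoxy group, giving the 3,4-trans 4α→6 bond with the site fixed by the bromine, the closest known reaction type being the nickel/titanocene cross-electrophile coupling of epoxides with aryl bromides, and the hindered 1,2-disubstituted alkene of 22 being a poor acceptor for a stabilised benzylic radical.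

Step 19
Reactants: 30 tetra-O-benzylcatechin-(4α→6)-[(2S)-tetra-O-benzylflav-3-ene]
Product: 32 tetra-O-benzylcatechin-(4α→6)-[tetra-O-benzyl-3α,4α-epoxyflavan], via dimeric bromohydrin 31 (not isolated)
Conditions: NBS (1.0 equiv), THF–H2O 4:1, −30 °C, dark; cold extractive work-up; KOt-Bu (1.2 equiv), THF, −40 to 0 °C; filter through basic alumina, use at once
Reagents that add atoms: water, O (the oxirane oxygen); N-bromosuccinimide, O=C1CCC(=O)N1Br (bromine only in 31)
Why: Same bromohydrin formation/Williamson-type closure as in step 13, the alkene (now conjugated to a still richer, C6-alkylated ring A) remaining the most nucleophilic site, Br+ adding at 3β anti to the 2-aryl group, water at 4α, and rear-side closure placing the oxirane oxygen on the α face (epicatechin C3) while the free 3-OH of unit 1 is only reversibly deprotonated.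

Step 20
Reactants: 32 tetra-O-benzylcatechin-(4α→6)-[tetra-O-benzyl-3α,4α-epoxyflavan]; 28 8-iodo octa-O-benzyl epicatechin-(4β→8)-epicatechin
Product: 33 hexadeca-O-benzyl derivative of the target
Conditions: 32 (1.3 equiv, added over 3 h), NiCl2(dme) (20 mol %), 2,2'-bipyridine (20 mol %), Cp2TiCl2 (25 mol %), Mn powder (3 equiv), Et3N·HCl (1.5 equiv), DMPU, 25 °C
Reagents that add atoms: none
Why: Proposed new method: as in step 16, trivalent titanium opens the 3α,4α-epoxide at the benzylic C4–O bond and the C4 radical of unit 2 is intercepted on its β face (anti to the 3α-titanoxy and 2α-aryl groups) by the aryl nickel species from the only carbon–halogen bond present (C8–I of unit 3), so that reductive elimination from trivalent nickel gives the central 4β→8 bond and the free 3α-hydroxyl, the closest known reaction type being the nickel/titanocene cross-electrophile coupling of epoxides with aryl iodides.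

Step 21
Reactants: 33 hexadeca-O-benzyl tetramer
Product: 34 CNP0228086.1
Conditions: H2 (1 atm), Pd(OH)2/C, THF–MeOH–H2O, rt; filter, Sephadex LH-20, lyophilise
Reagents that add atoms: none
Why: Catalytic hydrogenolysis of benzyl aryl ethers under neutral conditions leaves the acid- and base-sensitive interflavan bonds and all eleven stereocentres untouched.

## Compound list
1 | resorcinol (benzene-1,3-diol) | Oc1cccc(O)c1 | starting material
2 | 1,3-bis[(4,4,5,5-tetramethyl-1,3,2-dioxaborolan-2-yl)oxy]benzene | CC1(C)OB(Oc2cccc(OB3OC(C)(C)C(C)(C)O3)c2)OC1(C)C | intermediate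
3 | 2-{3,5-bis[(4,4,5,5-tetramethyl-1,3,2-dioxaborolan-2-yl)oxy]phenyl}-4,4,5,5-tetramethyl-1,3,2-dioxaborolane | CC1(C)OB(Oc2cc(OB3OC(C)(C)C(C)(C)O3)cc(B3OC(C)(C)C(C)(C)O3)c2)OC1(C)C | intermediate
4 | phloroglucinol (benzene-1,3,5-triol) | Oc1cc(O)cc(O)c1 | intermediate
5 | ethyl propiolate | C#CC(=O)OCC | starting material
6 | 5,7-dihydroxycoumarin | O=c1ccc2c(O)cc(O)cc2o1 | intermediate
7 | 5,7-bis(benzyloxy)coumarin | O=c1ccc2c(OCc3ccccc3)cc(OCc3ccccc3)cc2o1 | intermediate
8 | 5,7-bis(benzyloxy)-2H-chromen-2-ol (racemic lactol) | OC1C=Cc2c(OCc3ccccc3)cc(OCc3ccccc3)cc2O1 | intermediate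
9 | 5,7-bis(benzyloxy)-2-ethoxy-2H-chromene (racemic acetal) | CCOC1C=Cc2c(OCc3ccccc3)cc(OCc3ccccc3)cc2O1 | intermediate
10 | catechol (benzene-1,2-diol) | Oc1ccccc1O | starting material
11 | 1,2-bis(benzyloxy)benzene | c1ccc(COc2ccccc2OCc2ccccc2)cc1 | intermediate
12 | 4-bromo-1,2-bis(benzyloxy)benzene | Brc1ccc(OCc2ccccc2)c(OCc2ccccc2)c1 | intermediate
13 | [3,4-bis(benzyloxy)phenyl]lithium | [Li]c1ccc(OCc2ccccc2)c(OCc2ccccc2)c1 | intermediate
14 | lithium [3,4-bis(benzyloxy)phenyl]triethoxyborate | [Li+].CCO[B-](OCC)(OCC)c1ccc(OCc2ccccc2)c(OCc2ccccc2)c1 | intermediate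
15 | diethyl [3,4-bis(benzyloxy)phenyl]boronate | CCOB(OCC)c1ccc(OCc2ccccc2)c(OCc2ccccc2)c1 | intermediate
16 | (2S)-5,7-bis(benzyloxy)-2-[3,4-bis(benzyloxy)phenyl]-2H-chromene (tetra-O-benzyl flav-3-ene, 2-aryl α) | c1c(OCc9ccccc9)cc(OCc9ccccc9)c2c1O[C@H](c1ccc(OCc9ccccc9)c(OCc9ccccc9)c1)C=C2 | intermediate
17 | 6,8-dibromo-5,7-dihydroxycoumarin | O=c1ccc2c(O)c(Br)c(O)c(Br)c2o1 | intermediate
18 | 6-bromo-5,7-dihydroxycoumarin | O=c1ccc2c(O)c(Br)c(O)cc2o1 | intermediate
19 | 6-bromo-5,7-bis(benzyloxy)coumarin | O=c1ccc2c(OCc3ccccc3)c(Br)c(OCc3ccccc3)cc2o1 | intermediate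
20 | 6-bromo-5,7-bis(benzyloxy)-2H-chromen-2-ol (racemic lactol) | OC1C=Cc2c(OCc3ccccc3)c(Br)c(OCc3ccccc3)cc2O1 | intermediate
21 | 6-bromo-5,7-bis(benzyloxy)-2-ethoxy-2H-chromene (racemic acetal) | CCOC1C=Cc2c(OCc3ccccc3)c(Br)c(OCc3ccccc3)cc2O1 | intermediate
22 | (2S)-6-bromo-5,7-bis(benzyloxy)-2-[3,4-bis(benzyloxy)phenyl]-2H-chromene | c1c(OCc9ccccc9)c(Br)c(OCc9ccccc9)c2c1O[C@H](c1ccc(OCc9ccccc9)c(OCc9ccccc9)c1)C=C2 | intermediate
23 | (2R,3S,4R)-3-bromo-5,7-bis(benzyloxy)-2-[3,4-bis(benzyloxy)phenyl]chroman-4-ol (3β-Br, 4α-OH) | c1c(OCc9ccccc9)cc(OCc9ccccc9)c2c1O[C@H](c1ccc(OCc9ccccc9)c(OCc9ccccc9)c1)[C@@H](Br)[C@@H]2O | intermediate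
24 | (2R,3R,4R)-5,7-bis(benzyloxy)-2-[3,4-bis(benzyloxy)phenyl]-3,4-epoxychromane (oxirane oxygen α, cis to the 2-aryl group) | c1c(OCc9ccccc9)cc(OCc9ccccc9)c2c1O[C@H](c1ccc(OCc9ccccc9)c(OCc9ccccc9)c1)[C@@H]1O[C@@H]12 | intermediate
25 | 5,7,3',4'-tetra-O-benzyl-(−)-epicatechin (2R,3R) | c1c(OCc9ccccc9)cc(OCc9ccccc9)c2c1O[C@H](c1ccc(OCc9ccccc9)c(OCc9ccccc9)c1)[C@H](O)C2 | intermediate
26 | 8-iodo-5,7,3',4'-tetra-O-benzyl-(−)-epicatechin (2R,3R) | Ic1c(OCc9ccccc9)cc(OCc9ccccc9)c2c1O[C@H](c1ccc(OCc9ccccc9)c(OCc9ccccc9)c1)[C@H](O)C2 | intermediate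
27 | octa-O-benzyl epicatechin-(4β→8)-epicatechin, both 3-OH free | c1c(OCc9ccccc9)cc(OCc9ccccc9)c2c1O[C@H](c1ccc(OCc9ccccc9)c(OCc9ccccc9)c1)[C@H](O)[C@H]2c1c(OCc9ccccc9)cc(OCc9ccccc9)c2c1O[C@H](c1ccc(OCc9ccccc9)c(OCc9ccccc9)c1)[C@H](O)C2 | intermediate
28 | 27 carrying iodine at C8 of the upper unit | Ic1c(OCc9ccccc9)cc(OCc9ccccc9)c2c1O[C@H](c1ccc(OCc9ccccc9)c(OCc9ccccc9)c1)[C@H](O)[C@H]2c1c(OCc9ccccc9)cc(OCc9ccccc9)c2c1O[C@H](c1ccc(OCc9ccccc9)c(OCc9ccccc9)c1)[C@H](O)C2 | intermediate
29 | (2R,3S,4S)-5,7-bis(benzyloxy)-2-[3,4-bis(benzyloxy)phenyl]-3,4-epoxychromane (oxirane oxygen β, trans to the 2-aryl group) | c1c(OCc9ccccc9)cc(OCc9ccccc9)c2c1O[C@H](c1ccc(OCc9ccccc9)c(OCc9ccccc9)c1)[C@H]1O[C@H]12 | intermediate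
30 | tetra-O-benzylcatechin (2R,3S, 3-OH free) joined 4α→6 to (2S)-tetra-O-benzylflav-3-ene | c1c(OCc9ccccc9)cc(OCc9ccccc9)c2c1O[C@H](c1ccc(OCc9ccccc9)c(OCc9ccccc9)c1)[C@@H](O)[C@@H]2c1c(OCc9ccccc9)cc2c(c1OCc9ccccc9)C=C[C@@H](c1ccc(OCc9ccccc9)c(OCc9ccccc9)c1)O2 | intermediate
31 | bromohydrin of 30 (lower unit 2α-aryl, 3β-Br, 4α-OH) | c1c(OCc9ccccc9)cc(OCc9ccccc9)c2c1O[C@H](c1ccc(OCc9ccccc9)c(OCc9ccccc9)c1)[C@@H](O)[C@@H]2c1c(OCc9ccccc9)cc2c(c1OCc9ccccc9)[C@@H](O)[C@H](Br)[C@@H](c1ccc(OCc9ccccc9)c(OCc9ccccc9)c1)O2 | intermediate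
32 | tetra-O-benzylcatechin-(4α→6)-[tetra-O-benzyl-3α,4α-epoxyflavan] (oxirane cis to the lower 2-aryl group) | c1c(OCc9ccccc9)cc(OCc9ccccc9)c2c1O[C@H](c1ccc(OCc9ccccc9)c(OCc9ccccc9)c1)[C@@H](O)[C@@H]2c1c(OCc9ccccc9)cc2c(c1OCc9ccccc9)[C@H]1O[C@H]1[C@@H](c1ccc(OCc9ccccc9)c(OCc9ccccc9)c1)O2 | intermediate
33 | hexadeca-O-benzyl derivative of the target, four 3-OH free | c1c(OCc9ccccc9)cc(OCc9ccccc9)c2c1O[C@H](c1ccc(OCc9ccccc9)c(OCc9ccccc9)c1)[C@@H](O)[C@@H]2c1c(OCc9ccccc9)cc2c(c1OCc9ccccc9)[C@H](c1c(OCc9ccccc9)cc(OCc9ccccc9)c3c1O[C@H](c1ccc(OCc9ccccc9)c(OCc9ccccc9)c1)[C@H](O)[C@H]3c1c(OCc9ccccc9)cc(OCc9ccccc9)c3c1O[C@H](c1ccc(OCc9ccccc9)c(OCc9ccccc9)c1)[C@H](O)C3)[C@@H](O)[C@@H](c1ccc(OCc9ccccc9)c(OCc9ccccc9)c1)O2 | intermediate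
34 | CNP0228086.1 | Oc1cc(O)c2c(c1)O[C@H](c1ccc(O)c(O)c1)[C@@H](O)[C@@H]2c1c(O)cc2c(c1O)[C@H](c1c(O)cc(O)c3c1O[C@H](c1ccc(O)c(O)c1)[C@H](O)[C@H]3c1c(O)cc(O)c3c1O[C@H](c1ccc(O)c(O)c1)[C@H](O)C3)[C@@H](O)[C@@H](c1ccc(O)c(O)c1)O2 | target

## Step count and risks
Total steps: 21.
Longest linear sequence: 12 steps (steps 1, 2, 3, 4, 8, 13, 14, 15, 16, 17, 20, 21; 1 → 4 → 6 → 7 → 9 → 16 → 24 → 25 → 26 → 27 → 28 → 33 → 34).

**Step 20** (most likely to fail). A bulky dimeric radical must meet a doubly ortho-substituted aryl nickel species, and this is the step that costs the most material.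
- The fallback leaves the radical manifold for this one bond and uses a polar Friedel–Crafts epoxide opening.
- It sets out from 32 and from the non-iodinated dimer 27, so step 17 is skipped.
- 32 is added slowly to 27 (3–4 equiv) and BF3·OEt2 in CH2Cl2 at −78 °C, and the Lewis acid ionises the benzylic C4–O bond.
- The free C8 of the upper unit of 27 is the most nucleophilic position because it has only one benzyloxy neighbour. It attacks anti to the C3 oxygen.
- The path comes back to the route at 33, and excess 27 is recovered. No new compound arises on this path (entry F0).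

**Step 19.** NBS must choose the alkene over three free ring A positions of a valuable dimer, and the product is labile.
- The fallback makes the epoxide at the monomer stage and reverses the order of assembly. It sets out from 22 and comes back at 33.
- 22 with NBS in wet THF at −20 °C gives (2R,3S,4R)-3,6-dibromo-5,7-bis(benzyloxy)-2-[3,4-bis(benzyloxy)phenyl]chroman-4-ol F1.
- KOt-Bu closes it to (2R,3R,4R)-6-bromo-5,7-bis(benzyloxy)-2-[3,4-bis(benzyloxy)phenyl]-3,4-epoxychromane F2.
- F2 is coupled with 28 under the conditions of step 16. The C8–I bond reacts well before the C6–Br bond buried between two benzyloxy groups, giving 6-bromo-dodeca-O-benzyl epicatechin-(4β→8)-epicatechin-(4β→8)-epicatechin F3.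
- F3 is finally coupled through its C6–Br bond with 29, made from 16 as in step 18, to give 33.

**Step 18.** This is oxidative addition and radical capture at a C6–Br bond flanked by two benzyloxy groups.
- The fallback replaces the cross-electrophile coupling by a preformed aryl metal and a polar anti opening of the epoxide. It sets out from 22 (with 29 made from 16 as before) and comes back at 30.
- 22 has no acidic hydrogen that competes at −78 °C. With t-BuLi (2.0 equiv) in THF it undergoes bromine–lithium exchange to (2S)-6-lithio-5,7-bis(benzyloxy)-2-[3,4-bis(benzyloxy)phenyl]-2H-chromene F4.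
- Cold 29 and then BF3·OEt2 are added. The aryl group attacks the benzylic C4 from the α face, anti to the 3β oxygen.
- An NH4Cl quench gives 30 with the same 3,4-trans 4α→6 linkage.

Further compounds
F0 | step 20 | none | none
F1 | step 19 | (2R,3S,4R)-3,6-dibromo-5,7-bis(benzyloxy)-2-[3,4-bis(benzyloxy)phenyl]chroman-4-ol | c1c(OCc9ccccc9)c(Br)c(OCc9ccccc9)c2c1O[C@H](c1ccc(OCc9ccccc9)c(OCc9ccccc9)c1)[C@@H](Br)[C@@H]2O
F2 | step 19 | (2R,3R,4R)-6-bromo-5,7-bis(benzyloxy)-2-[3,4-bis(benzyloxy)phenyl]-3,4-epoxychromane | c1c(OCc9ccccc9)c(Br)c(OCc9ccccc9)c2c1O[C@H](c1ccc(OCc9ccccc9)c(OCc9ccccc9)c1)[C@@H]1O[C@@H]12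
F3 | step 19 | 6-bromo-dodeca-O-benzyl epicatechin-(4β→8)-epicatechin-(4β→8)-epicatechin | Brc1c(OCc9ccccc9)cc2c(c1OCc9ccccc9)[C@H](c1c(OCc9ccccc9)cc(OCc9ccccc9)c3c1O[C@H](c1ccc(OCc9ccccc9)c(OCc9ccccc9)c1)[C@H](O)[C@H]3c1c(OCc9ccccc9)cc(OCc9ccccc9)c3c1O[C@H](c1ccc(OCc9ccccc9)c(OCc9ccccc9)c1)[C@H](O)C3)[C@@H](O)[C@@H](c1ccc(OCc9ccccc9)c(OCc9ccccc9)c1)O2
F4 | step 18 | (2S)-6-lithio-5,7-bis(benzyloxy)-2-[3,4-bis(benzyloxy)phenyl]-2H-chromene | [Li]c1c(OCc9ccccc9)cc2c(c1OCc9ccccc9)C=C[C@@H](c1ccc(OCc9ccccc9)c(OCc9ccccc9)c1)O2
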